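**Strategy**

Ring A of the flavanone (C4a, C5, C6, C7, C8, C8a) is disconnected at C4a–C8a and C5–C6 into a 3-methoxy-4-prenylcyclobutenone and a lactate-derived siloxyalkyne. Their thermal benzannulation builds the pentasubstituted phloroglucinol in one operation and exploits its pattern of three oxygens at C5, C7 and C8a with prenyl at C8: O7 arrives as the methyl ether, O5 as a triisopropylsilyl ether and O8a as the only free phenol, flanked by prenyl and the C4a side chain. The side chain is then oxidised to the acetyl group, ring C is closed at the free phenol as a chromone, and C2 is set by asymmetric rhodium-catalysed arylation.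

Key step: step 6

**Remarks on the chemistry (assumptions)**

- The carbinol oxygen of the alkyne is carried as a triethylsilyl ether. It must later be removed beside an aryl triisopropylsilyl ether and on a benzylic carbon that ionises easily, which a more robust silyl group would not allow under mild buffered conditions.
- The lactate-derived centre is a spectator and is destroyed in step 8; the (S)-series is used only because ethyl (S)-lactate is the inexpensive form. Cyclobutenone 7 is racemic; its centre becomes aromatic in step 6.
- Assumption for step 10: the sense of induction is assigned by analogy with the arylation of cyclic enones, where an (S)-biaryl bisphosphine gives the (S)-3-aryl ketone. The same enone face corresponds to 2S in the flavanone. Should the sense prove reversed, the antipodal ligand is used.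

**Route**

Step 1
Reactants: 1 5-methylhex-4-enoic acid
Product: 2 5-methylhex-4-enoyl chloride
Conditions: (COCl)2 (1.2 equiv), DMF (cat.), CH2Cl2, 0 °C → rt; concentrated, used crude
Reagents that add atoms: oxalyl chloride, ClC(=O)C(=O)Cl
Why: Acid chloride formation under Vilsmeier-type DMF catalysis is standard, and at this temperature the trisubstituted alkene is not expected to add HCl.

Step 2
Reactants: 3 chloroacetaldehyde dimethyl acetal
Product: 5 methoxyacetylene, via sodium methoxyacetylide 4 (not isolated)
Conditions: NaNH2 (3.1 equiv), liquid NH3, −33 °C; NH3 evaporated; cold saturated aq. NaCl, −20 °C; distilled into a cold trap, kept as a cold Et2O solution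
Reagents that add atoms: none
Why: Two successive base-induced β-eliminations (loss of methanol, then of HCl) turn the chloroacetal into the alkoxyalkyne, which the third equivalent of amide holds as its acetylide until the cold aqueous quench; this is the standard preparation of methoxyacetylene.

Step 3
Reactants: 2 5-methylhex-4-enoyl chloride, 5 methoxyacetylene
Product: 7 3-methoxy-4-(3-methylbut-2-enyl)cyclobut-2-en-1-one (racemic), via prenylketene 6 (not isolated)
Conditions: Et3N (1.2 equiv), 5 (2.5 equiv), Et2O, −10 °C → rt, slow addition of 2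
Reagents that add atoms: none
Why: Dehydrochlorination gives the aldoketene, which undergoes the known (2+2) cycloaddition of ketenes with alkoxyacetylenes, the unoxygenated alkyne carbon bonding to the ketene carbonyl carbon so that methoxy sits at C3 and prenyl at C4; slow addition into excess alkyne suppresses ketene dimerisation, and the single CH2 link keeps the prenyl alkene from reaching the ketene.

Step 4
Reactants: 8 ethyl (S)-lactate
Product: 9 ethyl (S)-2-(triethylsilyloxy)propanoate
Conditions: Et3SiCl (1.1 equiv), imidazole (1.5 equiv), CH2Cl2, 0 °C → rt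
Reagents that add atoms: chlorotriethylsilane, CC[Si](Cl)(CC)CC
Why: Imidazole-mediated O-silylation of a secondary alcohol is routine and does not touch the stereocentre.

Step 5
Reactants: 9 ethyl (S)-2-(triethylsilyloxy)propanoate
Product: 12 (S)-3-(triethylsilyloxy)-1-(triisopropylsilyloxy)but-1-yne, via lithium dibromoenolate 10 (not isolated), via lithium ynolate 11 (not isolated)
Conditions: CH2Br2, lithium 2,2,6,6-tetramethylpiperidide, THF, −78 °C; then 9; LiN(SiMe3)2, −78 → −20 °C; n-BuLi, −78 °C → rt; i-Pr3SiCl, 0 °C → rt
Reagents that add atoms: dibromomethane, BrCBr; chlorotriisopropylsilane, CC(C)[Si](Cl)(C(C)C)C(C)C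
Why: Kowalski ester homologation stopped at the ynolate: LiCHBr2 adds to the ester, the amide base gives dibromoenolate 10, bromine–lithium exchange triggers the 1,2-shift of the carbinol carbon (with retention) to ynolate 11, and the bulky silyl chloride silylates on oxygen to give the ynol silyl ether.

Step 6
Reactants: 7 3-methoxy-4-(3-methylbut-2-enyl)cyclobut-2-en-1-one, 12 (S)-3-(triethylsilyloxy)-1-(triisopropylsilyloxy)but-1-yne
Product: 17 2-[(S)-1-(triethylsilyloxy)ethyl]-5-methoxy-6-(3-methylbut-2-enyl)-3-(triisopropylsilyloxy)phenol, via vinylketene 13 (not isolated), via vinylcyclobutenone 14 (not isolated), via dienylketene 15 (not isolated), via cyclohexadienone 16 (not isolated)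
Conditions: 7 (1.0 equiv), 12 (1.2 equiv), toluene (0.3 M), 80 °C then 110 °C, sealed tube, argon
Reagents that add atoms: none
Why: On heating, 7 undergoes conrotatory four-electron ring opening (prenyl rotating outward) to vinylketene 13, whose ketene C=C adds in a (2+2) sense to the electron-rich alkyne 12 to give 4-vinylcyclobutenone 14, and a second four-electron opening gives dienylketene 15. Ring A is then closed by thermal disrotatory six-electron electrocyclisation of 15 (re-forming the C8a–C8 bond) to cyclohexadienone 16, which tautomerises irreversibly to phenol 17, so that the net new skeletal bonds are C4a–C8a and C5–C6. The closest known reaction type is the Danheiser benzannulation of cyclobutenones with triisopropylsilyl ynol ethers, which gives resorcinol monosilyl ethers. No stereocentre is created: the centre of 7 becomes aromatic and the lactate-derived centre is a spectator. The selectivity needed is regiochemical and is secured by the polarisation of the siloxyalkyne, whose unoxygenated carbon bonds to the ketene carbonyl carbon, which places the side chain at C4a next to the new hydroxyl at C8a, the silyloxy group at C5, the methoxy group from C3 of 7 at C7 and the prenyl group from C4 of 7 at C8. Outward rotation puts the prenyl group trans to the ketene across the enol ether double bond of 13, so its alkene cannot reach the ketene and no intramolecular cycloaddition is expected.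

Step 7
Reactants: 17 2-[(S)-1-(triethylsilyloxy)ethyl]-5-methoxy-6-(3-methylbut-2-enyl)-3-(triisopropylsilyloxy)phenol
Product: 18 2-[(S)-1-hydroxyethyl]-5-methoxy-6-(3-methylbut-2-enyl)-3-(triisopropylsilyloxy)phenol
Conditions: HF·pyridine, pyridine, THF, 0 °C; NaHCO3 work-up; used directly
Reagents that add atoms: none
Why: Selective desilylation: fluoride buffered on the acidic side should cleave the small alkyl triethylsilyl ether much faster than the hindered aryl triisopropylsilyl ether, and the cold, weakly acidic medium is not expected to ionise the electron-rich benzylic C–O bond.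

Step 8
Reactants: 18 2-[(S)-1-hydroxyethyl]-5-methoxy-6-(3-methylbut-2-enyl)-3-(triisopropylsilyloxy)phenol
Product: 19 1-[2-hydroxy-4-methoxy-3-(3-methylbut-2-enyl)-6-(triisopropylsilyloxy)phenyl]ethan-1-one
Conditions: MnO2 (activated, 15 equiv), CH2Cl2, rt
Reagents that add atoms: none
Why: Benzylic alcohol oxidation with MnO2, a surface oxidant selective for benzylic carbinols, should leave the free phenol, the aryl silyl ether and the trisubstituted alkene untouched; the lactate-derived centre is removed here by design.

Step 9
Reactants: 19 1-[2-hydroxy-4-methoxy-3-(3-methylbut-2-enyl)-6-(triisopropylsilyloxy)phenyl]ethan-1-one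
Product: 21 7-methoxy-8-(3-methylbut-2-enyl)-5-(triisopropylsilyloxy)-4H-chromen-4-one, via enaminone 20 (not isolated)
Conditions: Me2NCH(OMe)2 (3 equiv), toluene, 90 °C; evaporated; TsOH·H2O (1.2 equiv), CH2Cl2, 0 °C → rt
Reagents that add atoms: N,N-dimethylformamide dimethyl acetal, COC(OC)N(C)C
Why: Enaminone formation from the methyl ketone and the amide acetal, then acid-promoted addition–elimination of the only free phenol (O at C8a) at the β-carbon with loss of dimethylamine, closes ring C by the established enaminone route to chromones; because O5 is silylated, only the 8-prenyl isomer can form.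

Step 10
Reactants: 21 7-methoxy-8-(3-methylbut-2-enyl)-5-(triisopropylsilyloxy)-4H-chromen-4-one, 22 4-methoxyphenylboronic acid
Product: 23 (S)-7-methoxy-2-(4-methoxyphenyl)-8-(3-methylbut-2-enyl)-5-(triisopropylsilyloxy)chroman-4-one
Conditions: [RhCl(C2H4)2]2 (2.5 mol%), (S)-2,2′-bis[bis(3,4,5-trifluorophenyl)phosphino]-6,6′-dimethoxy-1,1′-biphenyl (6 mol%), 22 (3 equiv), aq. KOH (10 mol%), toluene/H2O (10:1), 30 °C
Reagents that add atoms: none
Why: Hayashi–Miyaura asymmetric 1,4-addition, established for chromones with electron-poor biaryl bisphosphine complexes of monovalent rhodium: the aryl–rhodium species formed from 22 inserts the C2=C3 bond on the enone face left open by the (S)-ligand, which corresponds to 2S, and hydrolysis of the rhodium enolate releases 23.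

Step 11
Reactants: 23 (S)-7-methoxy-2-(4-methoxyphenyl)-8-(3-methylbut-2-enyl)-5-(triisopropylsilyloxy)chroman-4-one
Product: 24 flowerine, (S)-5-hydroxy-7-methoxy-2-(4-methoxyphenyl)-8-(3-methylbut-2-enyl)chroman-4-one
Conditions: Bu4NF (1.2 equiv), AcOH (1.5 equiv), THF, 0 °C
Reagents that add atoms: none
Why: Fluoride cleavage of the aryl silyl ether, buffered with acetic acid so that no phenoxide or enolate builds up, should free the C5 hydroxyl without retro-oxa-Michael opening of ring C and hence without racemisation at C2.

**Compound list**

1 | 5-methylhex-4-enoic acid | CC(C)=CCCC(=O)O | starting material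
2 | 5-methylhex-4-enoyl chloride | CC(C)=CCCC(=O)Cl | intermediate
3 | chloroacetaldehyde dimethyl acetal (2-chloro-1,1-dimethoxyethane) | COC(CCl)OC | starting material
4 | sodium methoxyacetylide | COC#[C-].[Na+] | intermediate (not isolated)
5 | methoxyacetylene (methoxyethyne) | COC#C | intermediate
6 | prenylketene (5-methylhexa-1,4-dien-1-one) | O=C=CCC=C(C)C | intermediate (not isolated)
7 | 3-methoxy-4-(3-methylbut-2-enyl)cyclobut-2-en-1-one (racemic) | COC1=CC(=O)C1CC=C(C)C | intermediate
8 | ethyl (S)-lactate | C[C@H](O)C(=O)OCC | starting material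
9 | ethyl (S)-2-(triethylsilyloxy)propanoate | C[C@H](O[Si](CC)(CC)CC)C(=O)OCC | intermediate
10 | lithium (S)-1,1-dibromo-3-(triethylsilyloxy)but-1-en-2-olate | C[C@H](O[Si](CC)(CC)CC)C([O-])=C(Br)Br.[Li+] | intermediate (not isolated)
11 | lithium (S)-3-(triethylsilyloxy)but-1-yn-1-olate | C[C@H](O[Si](CC)(CC)CC)C#C[O-].[Li+] | intermediate (not isolated)
12 | (S)-3-(triethylsilyloxy)-1-(triisopropylsilyloxy)but-1-yne | C[C@H](O[Si](CC)(CC)CC)C#CO[Si](C(C)C)(C(C)C)C(C)C | intermediate
13 | (3Z)-3-methoxy-7-methylocta-1,3,6-trien-1-one (vinylketene) | O=C=C/C(OC)=C/CC=C(C)C | intermediate (not isolated)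
14 | 4-[(1Z)-1-methoxy-5-methylhexa-1,4-dien-1-yl]-2-[(1S)-1-(triethylsilyloxy)ethyl]-3-(triisopropylsilyloxy)cyclobut-2-en-1-one (both configurations at C4 of the ring) | C[C@H](O[Si](CC)(CC)CC)C1=C(O[Si](C(C)C)(C(C)C)C(C)C)C(/C(OC)=C/CC=C(C)C)C1=O | intermediate (not isolated)
15 | (3E,5Z)-5-methoxy-9-methyl-2-[(1S)-1-(triethylsilyloxy)ethyl]-3-(triisopropylsilyloxy)deca-1,3,5,8-tetraen-1-one (dienylketene) | C[C@H](O[Si](CC)(CC)CC)C(=C=O)/C(O[Si](C(C)C)(C(C)C)C(C)C)=C\C(OC)=C\CC=C(C)C | intermediate (not isolated)
16 | 5-methoxy-6-(3-methylbut-2-enyl)-2-[(1S)-1-(triethylsilyloxy)ethyl]-3-(triisopropylsilyloxy)cyclohexa-2,4-dien-1-one (both configurations at C6) | C[C@H](O[Si](CC)(CC)CC)C1=C(O[Si](C(C)C)(C(C)C)C(C)C)C=C(OC)C(CC=C(C)C)C1=O | intermediate (not isolated)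
17 | 2-[(S)-1-(triethylsilyloxy)ethyl]-5-methoxy-6-(3-methylbut-2-enyl)-3-(triisopropylsilyloxy)phenol | C[C@H](O[Si](CC)(CC)CC)c1c(O)c(CC=C(C)C)c(OC)cc1O[Si](C(C)C)(C(C)C)C(C)C | intermediate
18 | 2-[(S)-1-hydroxyethyl]-5-methoxy-6-(3-methylbut-2-enyl)-3-(triisopropylsilyloxy)phenol | C[C@H](O)c1c(O)c(CC=C(C)C)c(OC)cc1O[Si](C(C)C)(C(C)C)C(C)C | intermediate
19 | 1-[2-hydroxy-4-methoxy-3-(3-methylbut-2-enyl)-6-(triisopropylsilyloxy)phenyl]ethan-1-one | CC(=O)c1c(O)c(CC=C(C)C)c(OC)cc1O[Si](C(C)C)(C(C)C)C(C)C | intermediate
20 | (E)-3-(dimethylamino)-1-[2-hydroxy-4-methoxy-3-(3-methylbut-2-enyl)-6-(triisopropylsilyloxy)phenyl]prop-2-en-1-one | CN(C)/C=C/C(=O)c1c(O)c(CC=C(C)C)c(OC)cc1O[Si](C(C)C)(C(C)C)C(C)C | intermediate (not isolated)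
21 | 7-methoxy-8-(3-methylbut-2-enyl)-5-(triisopropylsilyloxy)-4H-chromen-4-one | O=c1ccoc2c1c(O[Si](C(C)C)(C(C)C)C(C)C)cc(OC)c2CC=C(C)C | intermediate
22 | 4-methoxyphenylboronic acid | COc1ccc(B(O)O)cc1 | starting material
23 | (S)-7-methoxy-2-(4-methoxyphenyl)-8-(3-methylbut-2-enyl)-5-(triisopropylsilyloxy)chroman-4-one | COc1ccc([C@@H]2CC(=O)c3c(O[Si](C(C)C)(C(C)C)C(C)C)cc(OC)c(CC=C(C)C)c3O2)cc1 | intermediate
24 | flowerine, (S)-5-hydroxy-7-methoxy-2-(4-methoxyphenyl)-8-(3-methylbut-2-enyl)chroman-4-one | COc1ccc([C@@H]2CC(=O)c3c(O)cc(OC)c(CC=C(C)C)c3O2)cc1 | target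

**Step count and risk**

Total step count: 11.
Longest linear sequence: 8 steps (1 → 2 → 7 → 17 → 18 → 19 → 21 → 23 → 24; the branch 8 → 9 → 12 → 17 is equally long).

The three steps most likely to fail:

Step 6 (key step). The vinylketene 13 may dimerise or oligomerise faster than it is intercepted by the hindered, propargylically oxygenated alkyne 12, or the cascade may stall at 14. The fallback buys ring A instead of building it. It does not branch from an intermediate: no numbered compound before 19 is used. It sets out from commercial 1-(2,6-dihydroxy-4-methoxyphenyl)ethan-1-one F1 and comes back to the route at 19. C-Prenylation of F1 with prenyl bromide (aq. KOH, 0 °C) should give, because F1 is symmetric, a single mono-C-prenyl isomer, 1-[2,6-dihydroxy-4-methoxy-3-(3-methylbut-2-enyl)phenyl]ethan-1-one F2. Silylation with i-Pr3SiCl and imidazole (DMF, rt) is then expected to take the hydroxyl flanked by hydrogen and not the one flanked by prenyl, which gives 19 with the same oxygen differentiation.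

Step 10. Carbometalation of the electron-rich chromone with its bulky peri silyloxy group may be slow, so that protodeboronation of 22 wins, or facial selectivity may be insufficient. The fallback forms the C2–O1 bond instead of the C2–aryl bond. It sets out from enaminone 20, isolated instead of being cyclised in step 9, and comes back at 23. Treatment of 20 with 4-MeOC6H4MgBr (2.5 equiv, THF, 0 °C) should deprotonate the phenol, add in a 1,4 sense and eliminate the amide, giving (E)-1-[2-hydroxy-4-methoxy-3-(3-methylbut-2-enyl)-6-(triisopropylsilyloxy)phenyl]-3-(4-methoxyphenyl)prop-2-en-1-one F3. Enantioselective intramolecular oxa-Michael addition of the free C8a phenol, catalysed by a cinchona-alkaloid-derived bifunctional thiourea (quinine series or its pseudoenantiomer, whichever delivers 2S; toluene, rt), then closes ring C to 23. Enrichment by crystallisation is foreseen if needed.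

Step 5. The carbenoid rearrangement may be incomplete, the alkyllithium may attack the triethylsilyl ether, or the ynolate may be silylated on carbon instead of oxygen. The fallback makes the ynolate by oxidation of an acetylide and not by rearrangement. It sets out from 9 and comes back at 12. Reduction of 9 with i-Bu2AlH (toluene, −78 °C) should give (S)-2-(triethylsilyloxy)propanal F4. Ohira–Bestmann homologation (dimethyl (1-diazo-2-oxopropyl)phosphonate, K2CO3, MeOH, 0 °C) should give (S)-3-(triethylsilyloxy)but-1-yne F5. Deprotonation with n-BuLi and oxidation of the lithium acetylide with lithium tert-butyl peroxide (from t-BuOOH and LiN(SiMe3)2; THF, −78 → 0 °C) gives ynolate 11, which is silylated on oxygen with triisopropylsilyl triflate to give 12. Any erosion of configuration at the aldehyde stage is harmless, since this centre is oxidised in step 8.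

**Further compounds**

F1 | step 6 | 1-(2,6-dihydroxy-4-methoxyphenyl)ethan-1-one | CC(=O)c1c(O)cc(OC)cc1O
F2 | step 6 | 1-[2,6-dihydroxy-4-methoxy-3-(3-methylbut-2-enyl)phenyl]ethan-1-one | CC(=O)c1c(O)cc(OC)c(CC=C(C)C)c1O
F3 | step 10 | (E)-1-[2-hydroxy-4-methoxy-3-(3-methylbut-2-enyl)-6-(triisopropylsilyloxy)phenyl]-3-(4-methoxyphenyl)prop-2-en-1-one | COc1ccc(/C=C/C(=O)c2c(O)c(CC=C(C)C)c(OC)cc2O[Si](C(C)C)(C(C)C)C(C)C)cc1
F4 | step 5 | (S)-2-(triethylsilyloxy)propanal | C[C@H](O[Si](CC)(CC)CC)C=O
F5 | step 5 | (S)-3-(triethylsilyloxy)but-1-yne | C[C@H](O[Si](CC)(CC)CC)C#C
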